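(Readings and results are calculated on assumed constants.)

No rate constants are given for this flask, so we read what we need from the two earlier runs.

| flask | J | remark | time |
|---|---|---|---|
| theta | 0.026 M | run made earlier |  |
| zeta | 0.040 M | run made earlier |  |
| flask | 0.053 M |  | 10 d |

| run | time / d | D / % | Q / % |
|---|---|---|---|
| theta | 0.500 | 33.0 | 59.4 |
| theta | 0.833 | 33.3 | 59.0 |
| theta | 1.04 | 33.6 | 58.4 |
| theta | 1.67 | 33.4 | 57.7 |
| theta | 2.50 | 34.0 | 57.8 |
| theta | 4.00 | 34.9 | 57.6 |
| theta | 6.00 | 34.7 | 56.6 |
| zeta | 0.833 | 30.9 | 64.3 |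
| zeta | 1.67 | 27.2 | 66.0 |
| zeta | 2.50 | 27.0 | 67.1 |
| zeta | 3.00 | 26.7 | 68.7 |
| zeta | 4.00 | 25.1 | 69.9 |
| zeta | 5.00 | 24.0 | 69.9 |
| zeta | 6.00 | 24.4 | 69.3 |

(each reading ± 0.5 percentage points)

- a reading or a percentage of Q counts all its forms, free or not

1. share of D in D plus Q at 80 s
2. share of D in D plus Q at 2.0 h
3. share of D in D plus Q at 10 d
4. which of D and Q there is more of at 10 d

Our first way is the early split, a selectivity under kinetic control. At 0.500 d the theta run has a D share of 35.7 %, and we take that share for 80 s and 2.0 h in the flask. This way gives the same share for 10 d.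

Our second way works with the concentration of D that is left, not with the percentage made. The last theta reading gives D at 9.02 mM. If that concentration holds at the zeta charge too, the last zeta reading should show 22.6 % of its charge as D. The split, with the 93.7 % of the charge found as D plus Q in the last zeta reading, says 33.5 %. The reading is 24.4 %, closer to the second way. So in the zeta run the split cheats at late times.

The zeta readings come down to 9.76 mM from 12.4 mM, while the theta readings climb to 9.02 mM from 8.58 mM. We therefore take the midpoint as the resting level of D, 9.39 mM. What to watch is D as a concentration. In the flask this level is 17.7 % of the charge. With the recovery of the last zeta reading, we reckon a D share at 10 d of 18.9 %, and we expect Q to lead.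

The forecast gives 35.5 %, 35 % and 20.5 %, the last above ours, with Q ahead, reasoning that “D levels off near 0.0095–0.0097 M”.

The flask gives 33.4 %, 34.8 % and 18.3 %, with Q ahead.

    J ⇌ Q (K = 5.80, k = 0.0200 min⁻¹)
    J ⇌ D (K = 25.0, k = 0.00990 min⁻¹)
    Q ⇌ E (K = 0.770, k = 0.0170 min⁻¹)
    L ⇌ Q, rate k4*(cs4 - [Q]) while solid is left; crystals form when [Q] > cs4 (solubility = 2.10 mM, k = 0.160 min⁻¹)
    Q → X (k = 1.50 × 10⁻⁵ min⁻¹)

The half-life of D for going back through the reaction of J to D is 1.2 d, shorter than the 10 d of this flask. The half-life of dissolved Q by the reaction to X at that time is 32 d, longer than those 10 d. The flask ends with D at 9.25 mM, against our resting level of 9.39 mM. For the same flask charged with 0.021 M of J, that level is 44.7 % of the charge, and D there stands at 42.9 % of its charge at 10 d.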